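## Retrosynthetic overview

1. Target ⇒ 7-endo bicyclo[3.3.1]nonane-2,4,9-trione (bridgehead benzoyl, C5 geranyl, C3 and C7 prenyl). The seven-membered carbocycle and the 1,2-dioxepane are disconnected together as one aerobic radical chain (C3 radical → 7-exo C–C, O2, 7-exo peroxyl closure, O2), not as a peroxidation of a finished cage.
2. Bicycle ⇒ monocyclic dearomatised acylphloroglucinol with a tertiary carbinol side chain. Ring B is closed last, at the benzoyl-bearing carbon, by an SN1 alkylation made regiospecific by a traceless bromine at C3.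
3. Monocycle ⇒ δ-lactone acid + dianion of 7-methyl-1-phenyloct-6-ene-1,3-dione. Ring A forms by acylation and Dieckmann closure; the lactone oxygen is a placeholder for C1.
4. δ-Lactone acid ⇒ (R)-lavandulol + di-tert-butyl malonate + geranyl bromide. The lactone ring relays the lavandulol stereocentre (C7) to the quaternary C5 by trans alkylation; all later stereocentres follow from these two.
5. Order of ring formation: sacrificial lactone → ring A → ring B → carbocycle and dioxepane in one operation.

Assumption: (R)-(−)-lavandulol (1), the natural enantiomer, is bought as such; the cheaper racemate can be resolved by lipase acylation if needed.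

Atom labels C1–C9 are those of the bicyclo[3.3.1]nonane core made in step 7 (C1 benzoyl bridgehead, C3 prenylated enol carbon, C5 geranyl bridgehead, C7 CH with prenyl, C8 CMe2, C9 bridging ketone) and are used for the same atoms throughout.

## Route

Step 1
Reactants: 1 (R)-lavandulol
Product: 2 (R)-lavandulyl iodide
Conditions: I2, PPh3, imidazole, CH2Cl2, 0 to 23 °C
Reagents that add atoms: iodine, II
Why: Appel-type iodination of the primary alcohol by SN2 at CH2, so the adjacent stereocentre is not touched.

Step 2
Reactants: 2 (R)-lavandulyl iodide; 3 di-tert-butyl malonate (1.5 equiv)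
Product: 4 di-tert-butyl 2-[(2S)-5-methyl-2-(prop-1-en-2-yl)hex-4-en-1-yl]malonate
Conditions: NaH, THF/DMF (4:1), 0 to 60 °C
Reagents that add atoms: none
Why: Malonic ester alkylation (SN2 of the sodium enolate on the primary iodide); the stereocentre is beta to the reacting carbon and is carried through, and excess malonate suppresses dialkylation.

Step 3
Reactants: 4 di-tert-butyl lavandulylmalonate
Product: 5 (5S)-6,6-dimethyl-5-(3-methylbut-2-en-1-yl)-2-oxooxane-3-carboxylic acid (C3 epimers)
Conditions: CF3CO2H/CH2Cl2 (1:4), 0 to 23 °C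
Reagents that add atoms: none
Why: Acidolysis of both tert-butyl esters followed by Markovnikov hydroacyloxylation (acid-catalysed lactonisation) of the isopropenyl group through its tertiary cation gives the six-membered lactone whose ring oxygen marks the later position of C1; C7 keeps the lavandulol configuration and C5 (a CH between two carbonyls) stays epimerisable.

Step 4
Reactants: 5 lactone acid; 6 geranyl bromide
Product: 7 (3S,5S)-3-[(2E)-3,7-dimethylocta-2,6-dien-1-yl]-6,6-dimethyl-5-(3-methylbut-2-en-1-yl)-2-oxooxane-3-carboxylic acid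
Conditions: LiN(iPr)2 (2.2 equiv), THF, −78 °C; then 6, −78 to −20 °C; aq. citric acid
Reagents that add atoms: none
Why: Malonate-type C-alkylation of the lactone enolate–carboxylate dianion, in which geranyl bromide enters axially on the half-chair enolate anti to the pseudo-equatorial C7 prenyl arm, sets the quaternary C5 with geranyl trans and CO2H cis to that arm (the relationship a 7-endo bicycle needs); the minor cis lactone is removed by chromatography.

Step 5
Reactants: 8 benzoylacetone; 9 prenyl bromide
Product: 10 7-methyl-1-phenyloct-6-ene-1,3-dione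
Conditions: LiN(iPr)2 (2.2 equiv), THF, −78 to 0 °C; then 9, 0 °C
Reagents that add atoms: none
Why: Harris-type gamma-alkylation of a beta-diketone dianion, which reacts only at the terminal, more basic carbanion.

Step 6
Reactants: 7 geranylated lactone acid; 10 7-methyl-1-phenyloct-6-ene-1,3-dione (1.5 equiv)
Product: 13 (6S)-2-benzoyl-6-[(2E)-3,7-dimethylocta-2,6-dien-1-yl]-3,5-dihydroxy-6-[(2S)-2-(2-hydroxypropan-2-yl)-5-methylhex-4-en-1-yl]-4-(3-methylbut-2-en-1-yl)cyclohexa-2,4-dien-1-one, via imidazolide 11 (not isolated), via acylated lactone 12 (not isolated)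
Conditions: 7, 1,1'-carbonyldiimidazole, THF, 23 °C; then added to 10/LiN(iPr)2 (3.3 equiv), THF, −78 to 40 °C; aq. citric acid
Reagents that add atoms: none
Why: Acyl imidazole activation, gamma-acylation of the diketone dianion at the only strongly electrophilic carbonyl (Harris acylation) and intramolecular Claisen (Dieckmann-type) attack of the central carbon on the lactone carbonyl with loss of the tertiary alkoxide build ring A, driven by the triketone enolate; since the acid carbon becomes C4 and the lactone carbon C9, the C5 configuration is transferred unchanged and no new stereocentre forms.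

Step 7
Reactants: 13 monocyclic acylphloroglucinol carbinol
Product: 16 (1S,5S,7S)-1-benzoyl-5-[(2E)-3,7-dimethylocta-2,6-dien-1-yl]-4-hydroxy-8,8-dimethyl-3,7-bis(3-methylbut-2-en-1-yl)bicyclo[3.3.1]non-3-ene-2,9-dione, via C3-bromo monocycle 14 (not isolated), via C3-bromo bicycle 15 (not isolated)
Conditions: N-bromosuccinimide, CH2Cl2, −78 °C; then TfOH (10 mol %), (CF3)2CHOH, −40 to 0 °C; then aq. Na2SO3, 0 °C
Reagents that add atoms: none
Why: Proposed new method: N-bromosuccinimide brominates the most nucleophilic enol carbon C3, which makes it quaternary and leaves the benzoyl-bearing C1 as the only carbon nucleophile, so acid ionisation of the tertiary carbinol (C8 cation) can close ring B only at C1 (O-alkylation is reversible under acid, C-alkylation is not), the fixed C5 and C7 centres force the C7 prenyl arm endo and the bridge geometry fixes C1, and sulfite then removes bromine by halophilic attack to return the C3 enol; the closest known reactions are the formic acid-mediated cationic cyclisation of dearomatised acylphloroglucinols to bicyclo[3.3.1]nonane triones and the reductive dehalogenation of 2-bromo-1,3-diketones.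

Step 8
Reactants: 16 7-endo bicyclic trione
Product: 18 CNP0148771.1 (target), via hydroperoxide 17 (not isolated)
Conditions: Mn(OAc)3·2H2O (10 mol %), O2 (1 atm), AcOH/MeCN (1:1), 23 °C; then PPh3, 0 °C
Reagents that add atoms: dioxygen, O=O
Why: Proposed new method: trivalent manganese oxidises the C3 enol to a C3 radical that adds 7-exo to the endo C7 prenyl olefin (C3 is fixed by the cage, and the CMe2 terminus turns to the C4/C6 side, away from the C8 methyls and the benzoyl group, which sets the ring-fusion CH), the tertiary radical traps O2, the peroxyl radical closes 7-exo onto the C3 prenyl olefin with its CMe2 terminus outside the forming ring in a twist-chair transition state whose pucker is fixed by the cage (setting the peroxide CH), a second O2 and hydrogen abstraction from the enol of 16 carry the chain to the hydroperoxide, and PPh3 reduces only the hydroperoxide; the closest known reactions are manganese triacetate/O2 peroxidations of 1,3-dicarbonyls with olefins, oxidative radical cyclisations of prenylated acylphloroglucinols and peroxyl radical cyclisations in thiol–olefin co-oxygenation.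

## Compound list

1 | (R)-lavandulol, (2R)-5-methyl-2-(prop-1-en-2-yl)hex-4-en-1-ol | OC[C@H](CC=C(C)C)C(C)=C | starting material
2 | (R)-lavandulyl iodide, (3R)-3-(iodomethyl)-2,6-dimethylhepta-1,5-diene | IC[C@H](CC=C(C)C)C(C)=C | intermediate
3 | di-tert-butyl malonate | CC(C)(C)OC(=O)CC(=O)OC(C)(C)C | starting material
4 | di-tert-butyl 2-[(2S)-5-methyl-2-(prop-1-en-2-yl)hex-4-en-1-yl]malonate | CC(C)=CC[C@@H](CC(C(=O)OC(C)(C)C)C(=O)OC(C)(C)C)C(C)=C | intermediate
5 | (5S)-6,6-dimethyl-5-(3-methylbut-2-en-1-yl)-2-oxooxane-3-carboxylic acid, C3 epimers | O=C1OC(C)(C)[C@@H](CC=C(C)C)CC1C(=O)O | intermediate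
6 | geranyl bromide, (2E)-1-bromo-3,7-dimethylocta-2,6-diene | CC(C)=CCC/C(C)=C/CBr | starting material
7 | (3S,5S)-3-[(2E)-3,7-dimethylocta-2,6-dien-1-yl]-6,6-dimethyl-5-(3-methylbut-2-en-1-yl)-2-oxooxane-3-carboxylic acid; geranyl trans and CO2H cis to the C5 prenyl arm | O=C1OC(C)(C)[C@@H](CC=C(C)C)C[C@@]1(C/C=C(\C)CCC=C(C)C)C(=O)O | intermediate
8 | benzoylacetone, 1-phenylbutane-1,3-dione | CC(=O)CC(=O)c1ccccc1 | starting material
9 | prenyl bromide, 1-bromo-3-methylbut-2-ene | CC(C)=CCBr | starting material
10 | 7-methyl-1-phenyloct-6-ene-1,3-dione | CC(C)=CCCC(=O)CC(=O)c1ccccc1 | intermediate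
11 | imidazolide of 7 (N-acyl imidazole, same stereocentres) | O=C1OC(C)(C)[C@@H](CC=C(C)C)C[C@@]1(C/C=C(\C)CCC=C(C)C)C(=O)n1ccnc1 | intermediate (not isolated)
12 | acylated lactone: lactone of 7 carrying the 2-prenyl-3,5-dioxo-5-phenylpentanoyl chain at C3 | O=C1OC(C)(C)[C@@H](CC=C(C)C)C[C@@]1(C/C=C(\C)CCC=C(C)C)C(=O)C(CC=C(C)C)C(=O)CC(=O)c1ccccc1 | intermediate (not isolated)
13 | (6S)-2-benzoyl-6-geranyl-3,5-dihydroxy-6-[(2S)-2-(2-hydroxypropan-2-yl)-5-methylhex-4-en-1-yl]-4-prenylcyclohexa-2,4-dien-1-one | O=C1C(C(=O)c2ccccc2)=C(O)C(CC=C(C)C)=C(O)[C@]1(C/C=C(\C)CCC=C(C)C)C[C@H](CC=C(C)C)C(C)(C)O | intermediate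
14 | C3-bromo monocycle: 13 with Br and prenyl on sp3 C3 (C3 epimers), C2 and C4 as ketones | O=C1C(C(=O)c2ccccc2)=C(O)C(Br)(CC=C(C)C)C(=O)[C@]1(C/C=C(\C)CCC=C(C)C)C[C@H](CC=C(C)C)C(C)(C)O | intermediate (not isolated)
15 | C3-bromo bicycle: 1-benzoyl-3-bromo-5-geranyl-8,8-dimethyl-3,7-diprenylbicyclo[3.3.1]nonane-2,4,9-trione (1R,5R,7S core, C3 epimers) | CC(C)=CCC/C(C)=C/C[C@@]12C[C@H](CC=C(C)C)C(C)(C)[C@@](C(=O)c3ccccc3)(C1=O)C(=O)C(Br)(CC=C(C)C)C2=O | intermediate (not isolated)
16 | (1S,5S,7S)-1-benzoyl-5-geranyl-4-hydroxy-8,8-dimethyl-3,7-diprenylbicyclo[3.3.1]non-3-ene-2,9-dione (7-endo prenyl) | CC(C)=CCC/C(C)=C/C[C@@]12C[C@H](CC=C(C)C)C(C)(C)[C@@](C(=O)c3ccccc3)(C1=O)C(=O)C(CC=C(C)C)=C2O | intermediate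
17 | hydroperoxide: target with C(CH3)2OOH in place of C(CH3)2OH | CC(C)=CCC/C(C)=C/C[C@]12C[C@@H]3C[C@@H]4C(C)(C)OO[C@H](C(C)(C)OO)C[C@@]4(C1=O)C(=O)[C@](C(=O)c1ccccc1)(C2=O)C3(C)C | intermediate (not isolated)
18 | CNP0148771.1: homoadamantane trione with bridgehead benzoyl, bridgehead geranyl and fused 1,2-dioxepane bearing the 2-hydroxypropan-2-yl group | CC(C)=CCC/C(C)=C/C[C@]12C[C@@H]3C[C@@H]4C(C)(C)OO[C@H](C(C)(C)O)C[C@@]4(C1=O)C(=O)[C@](C(=O)c1ccccc1)(C2=O)C3(C)C | target

## Step count and risks

Total step count: 8. Longest linear sequence: 7 steps (steps 1, 2, 3, 4, 6, 7, 8).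

Most likely to fail:

**Step 7.** The benzoyl-bearing C1 is a weak nucleophile and must bond to a tertiary cation. O-alkylation, elimination at C8 and acid damage to the geranyl chain compete, and the cyclised product is non-enolisable. Fallback: the benzoyl group is introduced last at the bridgehead. It sets out from 7 and returns at 16. Imidazolide 11 is acylated with the dianion of methyl 7-methyl-3-oxooct-6-enoate F2 (from the dianion of methyl acetoacetate and 9) and closed onto the lactone as in step 6, giving the 2-methoxycarbonyl monocycle F3. NaCl in wet DMSO (130 °C) removes the ester to the monocycle F4, whose only unsubstituted enol carbon is C1. Catalytic TfOH in (CF3)2CHOH then closes ring B at C1, which is less hindered than the prenylated C3, to the bridgehead-H bicycle F5, which keeps an enolisable 1,3-diketone. Me3SiCHN2 gives the methyl enol ether F6. Lithium 2,2,6,6-tetramethylpiperidide followed by benzoyl chloride benzoylates the bridgehead to give the benzoylated methyl enol ether F7. LiCl in DMSO (120 °C) cleaves the methyl ether to give 16.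

**Step 8.** The 7-exo peroxyl closure must outrun hydrogen abstraction or reduction of the peroxyl radical. Two stereocentres (the ring-fusion CH and the peroxide CH) rest on substrate control that I have argued from geometry but could not verify. Fallback: the two radical events are separated. It sets out from 16 and returns at 18. Mn(OAc)3·2H2O (2.2 equiv) and Cu(OAc)2·H2O (1 equiv) in degassed AcOH give the isopropenyl homoadamantane F8; divalent copper oxidises the tertiary radical to the olefin. Co(acac)2, O2 and Et3SiH (Mukaiyama–Isayama peroxidation) then generate the peroxyl radical at the same carbon by hydrogen-atom transfer to the isopropenyl group, which reacts faster than the trisubstituted olefins. The same 7-exo closure and a second O2 capture give the triethylsilyl peroxide F9. K2CO3 in MeOH frees hydroperoxide 17 and PPh3 gives 18.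

**Step 6.** A hindered secondary carbanion must acylate an alpha-quaternary acyl imidazole, and a stabilised carbon must then open a hindered lactone. Fallback: prenyl is installed after ring A. It sets out from 7 and returns at 13. Imidazolide 11 is treated with the dianion of commercial benzoylacetone 8 (an unhindered CH2 carbanion) and closed onto the lactone, giving the C3-unsubstituted monocycle F1. C-prenylation at its only free enol carbon (9, aq. KOH, 0 °C) gives 13. Step 5 is then not needed.

## Further compounds

F1 | step 6 | C3-unsubstituted monocycle: 13 without the C4 prenyl group (6S, side chain 2S) | O=C1C(C(=O)c2ccccc2)=C(O)C=C(O)[C@]1(C/C=C(\C)CCC=C(C)C)C[C@H](CC=C(C)C)C(C)(C)O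
F2 | step 7 | methyl 7-methyl-3-oxooct-6-enoate | COC(=O)CC(=O)CCC=C(C)C
F3 | step 7 | 2-methoxycarbonyl monocycle: 13 with CO2CH3 in place of benzoyl | O=C1C(C(=O)OC)=C(O)C(CC=C(C)C)=C(O)[C@]1(C/C=C(\C)CCC=C(C)C)C[C@H](CC=C(C)C)C(C)(C)O
F4 | step 7 | monocycle without acyl group: 13 with H in place of benzoyl | O=C1C=C(O)C(CC=C(C)C)=C(O)[C@]1(C/C=C(\C)CCC=C(C)C)C[C@H](CC=C(C)C)C(C)(C)O
F5 | step 7 | bridgehead-H bicycle: 16 with H in place of benzoyl at C1 | CC(C)=CCC/C(C)=C/C[C@@]12C[C@H](CC=C(C)C)C(C)(C)[C@@H](C1=O)C(=O)C(CC=C(C)C)=C2O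
F6 | step 7 | methyl enol ether of F5 (4-methoxy) | CC(C)=CCC/C(C)=C/C[C@@]12C[C@H](CC=C(C)C)C(C)(C)[C@@H](C1=O)C(=O)C(CC=C(C)C)=C2OC
F7 | step 7 | benzoylated methyl enol ether: 16 as its 4-methyl ether | CC(C)=CCC/C(C)=C/C[C@@]12C[C@H](CC=C(C)C)C(C)(C)[C@@](C(=O)c3ccccc3)(C1=O)C(=O)C(CC=C(C)C)=C2OC
F8 | step 8 | isopropenyl homoadamantane: cage of 18 with prenyl on C3 and isopropenyl on the ring-fusion CH, no peroxide | CC(C)=CCC/C(C)=C/C[C@]12C[C@@H]3C[C@H](C(C)=C)[C@](CC=C(C)C)(C1=O)C(=O)[C@](C(=O)c1ccccc1)(C2=O)C3(C)C
F9 | step 8 | triethylsilyl peroxide: 17 as its O-triethylsilyl derivative | CC(C)=CCC/C(C)=C/C[C@]12C[C@@H]3C[C@@H]4C(C)(C)OO[C@H](C(C)(C)OO[Si](CC)(CC)CC)C[C@@]4(C1=O)C(=O)[C@](C(=O)c1ccccc1)(C2=O)C3(C)C
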